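**Retrosynthetic overview**

1. The target, 7α,15-diacetoxy-6β-hydroxylabda-8,13Z-diene (27), is traced back to the 6β,7α,15-triol and then to the trans-fused labda-8,13Z-dien-6-one 22 (C7 enolate hydroxylation, α-face hydride delivery at C6).
2. Ring B is closed last by joining C5 to C6: titanium-mediated reductive coupling of the ring A ketone carbon (C5) with a side-chain ester carbonyl (C6) in the monocyclic keto ester 20, followed by hydrolysis of the resulting enol ether (sets 5α-H).
3. Enabling feature: C5 is a non-enolisable ketone carbon of ring A flanked by the quaternary carbons C4 and C10, and the ester carbon C6 is held on the same side of the Z-configured tetrasubstituted C8=C9 alkene, so only the six-membered ring B can form.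
4. 20 comes from allenoate 18 and Me2CuLi (fixes the C8=C9 geometry); 18 from a ketene Wittig reaction of acid 14; 14 from dianion alkylation of keto acid 6 with the (Z)-iodide 12; C10 from Pd-catalysed decarboxylative asymmetric allylation of 2,2,6-trimethylcyclohexanone.
5. Order of rings: ring A is purchased (ketone 1); ring B is formed in step 11.

Key step: step 11

Remark: labdane numbering (C1–C20) is used for all positions; α is the face opposite the C10 methyl group; TBDPS = tert-butyl(diphenyl)silyl.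

**Route**

Step 1
Reactants: 1 2,2,6-trimethylcyclohexanone; 2 allyl chloroformate
Product: 4 allyl 2,6,6-trimethylcyclohex-1-en-1-yl carbonate, via lithium enolate 3 (not isolated)
Conditions: LiN(SiMe3)2, TMEDA, THF, −78 → 0 °C; then 2, −78 °C → rt
Reagents that add atoms: none
Why: Deprotonation can occur only at C6 (the other α-carbon is quaternary) and O-acylation of the lithium enolate by the chloroformate should give the enol carbonate (enolate O-acylation); no stereocentre is formed.

Step 2
Reactants: 4 allyl 2,6,6-trimethylcyclohex-1-en-1-yl carbonate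
Product: 5 (2R)-2-allyl-2,6,6-trimethylcyclohexan-1-one
Conditions: Pd2(dba)3 (2.5 mol %), (R)-t-Bu-PHOX (6 mol %), THF, 25 °C
Reagents that add atoms: none
Why: Decarboxylative asymmetric allylic alkylation (Tsuji–Trost type) in which the Pd-bound allyl/enolate pair recombines inside the chiral PHOX pocket, so the ligand sets the quaternary stereocentre (future C10) as (R), the sense expected by analogy with the (S)-ligand/(S)-ketone pairing known for 2-alkylcyclohexanone enol carbonates.

Step 3
Reactants: 5 (2R)-2-allyl-2,6,6-trimethylcyclohexan-1-one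
Product: 6 2-[(1R)-1,3,3-trimethyl-2-oxocyclohexyl]acetic acid
Conditions: RuCl3·xH2O (2 mol %), NaIO4 (4.2 equiv), CCl4/MeCN/H2O, rt
Reagents that add atoms: sodium periodate [Na+].[O-]I(=O)(=O)=O; water O
Why: RuO4-mediated oxidative cleavage of the terminal alkene (Sharpless conditions) should shorten allyl to carboxymethyl while the hindered non-enolisable ketone and the stereocentre stay untouched.

Step 4
Reactants: 7 (2Z)-3-methylpent-2-en-4-yn-1-ol
Product: 8 tert-butyl{[(2Z)-3-methylpent-2-en-4-yn-1-yl]oxy}diphenylsilane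
Conditions: t-BuPh2SiCl, imidazole, CH2Cl2, 0 °C → rt
Reagents that add atoms: tert-butyl(chloro)diphenylsilane CC(C)(C)[Si](Cl)(c1ccccc1)c1ccccc1
Why: Standard silylation of a primary allylic alcohol; the TBDPS ether is chosen to survive strong bases, cuprates, low-valent titanium and dilute acid.

Step 5
Reactants: 8 tert-butyl{[(2Z)-3-methylpent-2-en-4-yn-1-yl]oxy}diphenylsilane
Product: 9 tert-butyl{[(2Z)-3-methylpenta-2,4-dien-1-yl]oxy}diphenylsilane
Conditions: H2 (1 atm), Pd/CaCO3 poisoned with Pb(OAc)2 (Lindlar catalyst), quinoline, hexane/EtOAc, rt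
Reagents that add atoms: none
Why: Lindlar semihydrogenation should stop at the alkene stage and turn the terminal alkyne into a vinyl group without touching the trisubstituted (Z)-alkene.

Step 6
Reactants: 9 tert-butyl{[(2Z)-3-methylpenta-2,4-dien-1-yl]oxy}diphenylsilane
Product: 11 (3Z)-5-{[tert-butyl(diphenyl)silyl]oxy}-3-methylpent-3-en-1-ol, via B-alkyl-9-BBN adduct 10 (not isolated)
Conditions: 9-BBN, THF, 0 °C → rt; then NaOH, H2O2, 0 °C
Reagents that add atoms: hydrogen peroxide OO
Why: Hydroboration–oxidation in which the bulky borane adds anti-Markovnikov to the monosubstituted terminus of the diene (the trisubstituted alkene is far slower), giving the primary homoallylic alcohol with the (Z)-alkene intact.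

Step 7
Reactants: 11 (3Z)-5-{[tert-butyl(diphenyl)silyl]oxy}-3-methylpent-3-en-1-ol
Product: 12 tert-butyl{[(2Z)-5-iodo-3-methylpent-2-en-1-yl]oxy}diphenylsilane
Conditions: I2, PPh3, imidazole, CH2Cl2, 0 °C
Reagents that add atoms: iodine II
Why: Appel-type iodination (Garegg–Samuelsson conditions) should convert the primary alcohol into the iodide by SN2 under neutral conditions.

Step 8
Reactants: 6 2-[(1R)-1,3,3-trimethyl-2-oxocyclohexyl]acetic acid; 12 tert-butyl{[(2Z)-5-iodo-3-methylpent-2-en-1-yl]oxy}diphenylsilane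
Product: 14 (5Z)-7-{[tert-butyl(diphenyl)silyl]oxy}-5-methyl-2-[(1R)-1,3,3-trimethyl-2-oxocyclohexyl]hept-5-enoic acid (both C2 epimers), via dilithium enediolate 13 (not isolated)
Conditions: LiN(i-Pr)2 (2.2 equiv), THF, −78 → 0 °C; then 12, DMPU, −78 °C → rt; aq. HCl work-up
Reagents that add atoms: none
Why: Carboxylic acid dianion alkylation in which the only acidic C–H is on the carboxymethyl carbon (future C9) and SN2 on the primary iodide forms the C9–C11 bond; the new stereocentre forms unselectively but is erased in step 9.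

Step 9
Reactants: 14 (5Z)-7-{[tert-butyl(diphenyl)silyl]oxy}-5-methyl-2-[(1R)-1,3,3-trimethyl-2-oxocyclohexyl]hept-5-enoic acid; 15 methyl (triphenylphosphoranylidene)acetate
Product: 18 methyl (7Z)-9-{[tert-butyl(diphenyl)silyl]oxy}-7-methyl-4-[(1R)-1,3,3-trimethyl-2-oxocyclohexyl]nona-2,3,7-trienoate (both allene-axis epimers), via acid chloride 16 (not isolated), via ketene 17 (not isolated)
Conditions: (COCl)2, DMF (cat.), CH2Cl2, 0 °C → rt, evaporate; then 15, Et3N, CH2Cl2, 0 °C → rt
Reagents that add atoms: none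
Why: Dehydrochlorination of the acid chloride gives the disubstituted ketene, whose C=O undergoes Wittig olefination with the stabilised ylide (the standard route to 4,4-disubstituted 2,3-allenoates); the C9 stereocentre disappears and the allene axis, formed as a mixture, is erased in step 10.

Step 10
Reactants: 18 methyl (7Z)-9-{[tert-butyl(diphenyl)silyl]oxy}-7-methyl-4-[(1R)-1,3,3-trimethyl-2-oxocyclohexyl]nona-2,3,7-trienoate
Product: 20 methyl (3Z,7Z)-9-{[tert-butyl(diphenyl)silyl]oxy}-3,7-dimethyl-4-[(1R)-1,3,3-trimethyl-2-oxocyclohexyl]nona-3,7-dienoate, via lithium dienolate 19 (not isolated)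
Conditions: Me2CuLi (from MeLi, CuI), Et2O, −78 °C; sat. aq. NH4Cl at −78 °C
Reagents that add atoms: lithium dimethylcuprate [Li+].C[Cu-]C
Why: Organocuprate conjugate addition to the central carbon of the allenoate followed by kinetic α-protonation gives the β,γ-unsaturated ester; the methyl group approaches in the plane of the C9 substituents from the side of the CH2 chain, away from the quaternary ring carbon, which should place CH2CO2Me cis to ring A as the cyclisation requires.

Step 11
Reactants: 20 methyl (3Z,7Z)-9-{[tert-butyl(diphenyl)silyl]oxy}-3,7-dimethyl-4-[(1R)-1,3,3-trimethyl-2-oxocyclohexyl]nona-3,7-dienoate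
Product: 22 15-{[tert-butyl(diphenyl)silyl]oxy}labda-8,13Z-dien-6-one (5S,10S; 5α-H; trans-decalin), via methyl enol ether 21 (not isolated)
Conditions: TiCl3, LiAlH4, Et3N, DME, reflux, slow addition of 20 (high dilution); then 1 M HCl, THF, 0 °C
Reagents that add atoms: water O
Why: Low-valent titanium reduces the hindered, non-enolisable ring A ketone to a titanium-bound ketyl at C5, which adds to the ester carbonyl (C6) held nearby by the cis C8=C9 alkene; the titanium-bound α-methoxy diolate is then deoxygenated to the cyclic methyl enol ether 21, which dilute acid hydrolyses to the C6 ketone. The closest known reaction is the McMurry titanium-induced keto ester cyclisation to cycloalkanones. Ring B is closed as a six-membered carbocycle by this reductive carbonyl–carbonyl coupling, the ketyl carbon attacking the ester C=O in exo fashion, with C5–C6 as the only bond formed. The new C5 stereocentre is set in the hydrolysis: protonation of the enol ether at C5 from the α face, opposite the axial C10 methyl and the 4β-methyl group, should give the trans-decalin, which is also the thermodynamically preferred epimer next to the C6 ketone. The step needs selective activation of the ketone (esters are not reduced by this reagent and the ketone is too hindered to homocouple), cyclisation over oligomerisation (slow addition, preorganisation by the Z-alkene) and retention of the C8=C9 position (cold dilute acid, short contact time).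

Step 12
Reactants: 22 15-{[tert-butyl(diphenyl)silyl]oxy}labda-8,13Z-dien-6-one
Product: 24 15-{[tert-butyl(diphenyl)silyl]oxy}-7α-hydroxylabda-8,13Z-dien-6-one (5S,7S,10S), via potassium dienolate 23 (not isolated)
Conditions: KN(SiMe3)2, THF, −78 °C; 2-(benzenesulfonyl)-3-phenyloxaziridine, −78 °C; aq. NH4Cl
Reagents that add atoms: 2-(benzenesulfonyl)-3-phenyloxaziridine O=S(=O)(c1ccccc1)N1OC1c1ccccc1
Why: Enolate hydroxylation (Davis oxidation) in which kinetic deprotonation at the doubly activated C7 methylene gives the dienolate, which should be oxidised at its α-carbon from the α face (pseudoaxial attack, opposite the C10 and 4β methyl groups), setting 7α-OH.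

Step 13
Reactants: 24 15-{[tert-butyl(diphenyl)silyl]oxy}-7α-hydroxylabda-8,13Z-dien-6-one
Product: 25 15-{[tert-butyl(diphenyl)silyl]oxy}labda-8,13Z-diene-6β,7α-diol (5S,6S,7S,10S)
Conditions: NaBH4, MeOH/THF, −40 → 0 °C
Reagents that add atoms: none
Why: Borohydride reduction in which hydride attacks the C6 ketone from the α face, the β face being blocked by the syn-axial C10 and 4β methyl groups, to give the axial 6β-alcohol as is general for 6-oxo labdanes and drimanes.

Step 14
Reactants: 25 15-{[tert-butyl(diphenyl)silyl]oxy}labda-8,13Z-diene-6β,7α-diol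
Product: 26 labda-8,13Z-diene-6β,7α,15-triol (5S,6S,7S,10S)
Conditions: n-Bu4NF, AcOH (1:1), THF, rt
Reagents that add atoms: none
Why: Fluoride-mediated desilylation, buffered with acetic acid to avoid base-induced side reactions of the allylic diol.

Step 15
Reactants: 26 labda-8,13Z-diene-6β,7α,15-triol
Product: 27 7α,15-diacetoxy-6β-hydroxylabda-8,13Z-diene (5S,6S,7S,10S; the target)
Conditions: Ac2O (2.3 equiv), pyridine, DMAP (5 mol %), CH2Cl2, 0 °C, monitored
Reagents that add atoms: acetic anhydride CC(=O)OC(C)=O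
Why: Acetylation discriminating by steric hindrance: the primary C15 and the secondary allylic C7 hydroxyls should react, whereas the axial 6β-hydroxyl, syn-axial to two methyl groups, is expected to stay free under these mild conditions.

**Compound list**

1 | 2,2,6-trimethylcyclohexanone | CC1CCCC(C)(C)C1=O | starting material
2 | allyl chloroformate | C=CCOC(Cl)=O | starting material
3 | lithium 2,6,6-trimethylcyclohex-1-en-1-olate | [Li]OC1=C(C)CCCC1(C)C | intermediate
4 | allyl 2,6,6-trimethylcyclohex-1-en-1-yl carbonate | C=CCOC(=O)OC1=C(C)CCCC1(C)C | intermediate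
5 | (2R)-2-allyl-2,6,6-trimethylcyclohexan-1-one | O=C1C(C)(C)CCC[C@]1(C)CC=C | intermediate
6 | 2-[(1R)-1,3,3-trimethyl-2-oxocyclohexyl]acetic acid | O=C1C(C)(C)CCC[C@]1(C)CC(=O)O | intermediate
7 | (2Z)-3-methylpent-2-en-4-yn-1-ol | C#C/C(C)=C\CO | starting material
8 | tert-butyl{[(2Z)-3-methylpent-2-en-4-yn-1-yl]oxy}diphenylsilane | C#C/C(C)=C\CO[Si](c1ccccc1)(c1ccccc1)C(C)(C)C | intermediate
9 | tert-butyl{[(2Z)-3-methylpenta-2,4-dien-1-yl]oxy}diphenylsilane | C=C/C(C)=C\CO[Si](c1ccccc1)(c1ccccc1)C(C)(C)C | intermediate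
10 | 9-[(3Z)-5-{[tert-butyl(diphenyl)silyl]oxy}-3-methylpent-3-en-1-yl]-9-borabicyclo[3.3.1]nonane | C1CC2CCCC(C1)B2CC/C(C)=C\CO[Si](c1ccccc1)(c1ccccc1)C(C)(C)C | intermediate
11 | (3Z)-5-{[tert-butyl(diphenyl)silyl]oxy}-3-methylpent-3-en-1-ol | OCC/C(C)=C\CO[Si](c1ccccc1)(c1ccccc1)C(C)(C)C | intermediate
12 | tert-butyl{[(2Z)-5-iodo-3-methylpent-2-en-1-yl]oxy}diphenylsilane | ICC/C(C)=C\CO[Si](c1ccccc1)(c1ccccc1)C(C)(C)C | intermediate
13 | dilithium enediolate of acid 6 | O=C1C(C)(C)CCC[C@]1(C)C=C(O[Li])O[Li] | intermediate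
14 | (5Z)-7-{[tert-butyl(diphenyl)silyl]oxy}-5-methyl-2-[(1R)-1,3,3-trimethyl-2-oxocyclohexyl]hept-5-enoic acid (C2 epimers) | O=C1C(C)(C)CCC[C@]1(C)C(CC/C(C)=C\CO[Si](c2ccccc2)(c2ccccc2)C(C)(C)C)C(=O)O | intermediate
15 | methyl (triphenylphosphoranylidene)acetate | COC(=O)C=P(c1ccccc1)(c1ccccc1)c1ccccc1 | starting material
16 | acid chloride of 14 | O=C1C(C)(C)CCC[C@]1(C)C(CC/C(C)=C\CO[Si](c2ccccc2)(c2ccccc2)C(C)(C)C)C(Cl)=O | intermediate
17 | ketene from 16 | O=C1C(C)(C)CCC[C@]1(C)C(CC/C(C)=C\CO[Si](c2ccccc2)(c2ccccc2)C(C)(C)C)=C=O | intermediate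
18 | methyl (7Z)-9-{[tert-butyl(diphenyl)silyl]oxy}-7-methyl-4-[(1R)-1,3,3-trimethyl-2-oxocyclohexyl]nona-2,3,7-trienoate (allene-axis epimers) | O=C1C(C)(C)CCC[C@]1(C)C(CC/C(C)=C\CO[Si](c2ccccc2)(c2ccccc2)C(C)(C)C)=C=CC(=O)OC | intermediate
19 | lithium dienolate of ester 20 | O=C1C(C)(C)CCC[C@]1(C)/C(CC/C(C)=C\CO[Si](c2ccccc2)(c2ccccc2)C(C)(C)C)=C(/C)C=C(OC)O[Li] | intermediate
20 | methyl (3Z,7Z)-9-{[tert-butyl(diphenyl)silyl]oxy}-3,7-dimethyl-4-[(1R)-1,3,3-trimethyl-2-oxocyclohexyl]nona-3,7-dienoate | O=C1C(C)(C)CCC[C@]1(C)/C(CC/C(C)=C\CO[Si](c2ccccc2)(c2ccccc2)C(C)(C)C)=C(/C)CC(=O)OC | intermediate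
21 | 15-{[tert-butyl(diphenyl)silyl]oxy}-6-methoxylabda-5,8,13Z-triene | CC(C)(C)[Si](c3ccccc3)(c3ccccc3)OC/C=C(/C)CCC1=C(C)CC(OC)=C2C(C)(C)CCC[C@]12C | intermediate
22 | (5S,10S)-15-{[tert-butyl(diphenyl)silyl]oxy}labda-8,13Z-dien-6-one | CC(C)(C)[Si](c3ccccc3)(c3ccccc3)OC/C=C(/C)CCC1=C(C)CC(=O)[C@H]2C(C)(C)CCC[C@]12C | intermediate
23 | potassium 6,8-dienolate of ketone 22 | CC(C)(C)[Si](c3ccccc3)(c3ccccc3)OC/C=C(/C)CCC1=C(C)C=C(O[K])[C@H]2C(C)(C)CCC[C@]12C | intermediate
24 | (5S,7S,10S)-15-{[tert-butyl(diphenyl)silyl]oxy}-7α-hydroxylabda-8,13Z-dien-6-one | CC(C)(C)[Si](c3ccccc3)(c3ccccc3)OC/C=C(/C)CCC1=C(C)[C@H](O)C(=O)[C@H]2C(C)(C)CCC[C@]12C | intermediate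
25 | (5S,6S,7S,10S)-15-{[tert-butyl(diphenyl)silyl]oxy}labda-8,13Z-diene-6β,7α-diol | CC(C)(C)[Si](c3ccccc3)(c3ccccc3)OC/C=C(/C)CCC1=C(C)[C@H](O)[C@@H](O)[C@H]2C(C)(C)CCC[C@]12C | intermediate
26 | (5S,6S,7S,10S)-labda-8,13Z-diene-6β,7α,15-triol | OC/C=C(/C)CCC1=C(C)[C@H](O)[C@@H](O)[C@H]2C(C)(C)CCC[C@]12C | intermediate
27 | (5S,6S,7S,10S)-7α,15-diacetoxy-6β-hydroxylabda-8,13Z-diene | CC(=O)OC/C=C(/C)CCC1=C(C)[C@H](OC(C)=O)[C@@H](O)[C@H]2C(C)(C)CCC[C@]12C | target

**Step count and risks**

Total step count: 15. Longest linear sequence: 12 steps (7 → 27, steps 4–15); the ring A branch from 1 is 11 steps.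

Steps most likely to fail:

1. Step 11 (key step). The C5 ketyl may be quenched to the C5 carbinol or couple intermolecularly before it reaches the ester, or the allylic silyl ether may be cleaved by low-valent titanium. The fallback sets out from 20 and comes back at 22. i-Bu2AlH (CH2Cl2, −78 °C) should reduce the ester to the keto aldehyde F1. SmI2 (THF, t-BuOH, −78 °C → rt) should then close ring B by ketyl pinacol coupling to the 5,6-diol F2. SO3·pyridine/DMSO/Et3N should oxidise the secondary C6 carbinol to the 5-hydroxy-6-ketone F3. SmI2 in THF/MeOH (−78 °C) should then cleave the tertiary α-hydroxyl reductively, and protonation of the samarium enolate at C5 returns ketone 22.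

2. Step 9. Dehydrochlorination of the hindered acid chloride may be slow and C-acylation of the ylide may compete with ketene trapping. The fallback sets out from 14 (through acid chloride 16) and comes back at 18. 16 is treated with the lithium enolate of methyl acetate (2 equiv, THF, −78 °C) in a crossed Claisen acylation to give the β-keto ester F4. Tf2O with aqueous LiOH in toluene (5 °C) should give the (Z)-enol triflate F5. LiN(SiMe3)2 (THF, −78 °C) should then eliminate triflate through the γ-deprotonated dienolate to give allenoate 18.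

3. Step 12. Regio- and face control in the enolate oxidation may be lost, or base may cause migration of the C8=C9 double bond or transposition of the ketol. The fallback sets out from 22 and comes back at 24. Me3SiOTf/Et3N (CH2Cl2, 0 °C) should give the trimethylsilyl dienol ether F6. Dimethyldioxirane (acetone, −40 °C) should epoxidise the enol ether double bond from the α face under neutral conditions (Rubottom oxidation), and citric acid in MeOH should release the 7α-hydroxy ketone 24.

**Further compounds**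

F1 | step 11 | (3Z,7Z)-9-{[tert-butyl(diphenyl)silyl]oxy}-3,7-dimethyl-4-[(1R)-1,3,3-trimethyl-2-oxocyclohexyl]nona-3,7-dienal | O=C1C(C)(C)CCC[C@]1(C)/C(CC/C(C)=C\CO[Si](c2ccccc2)(c2ccccc2)C(C)(C)C)=C(/C)CC=O
F2 | step 11 | 15-{[tert-butyl(diphenyl)silyl]oxy}labda-8,13Z-diene-5,6-diol (C5/C6 epimers) | CC(C)(C)[Si](c3ccccc3)(c3ccccc3)OC/C=C(/C)CCC1=C(C)CC(O)C2(O)C(C)(C)CCC[C@]12C
F3 | step 11 | 15-{[tert-butyl(diphenyl)silyl]oxy}-5-hydroxylabda-8,13Z-dien-6-one (C5 epimers) | CC(C)(C)[Si](c3ccccc3)(c3ccccc3)OC/C=C(/C)CCC1=C(C)CC(=O)C2(O)C(C)(C)CCC[C@]12C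
F4 | step 9 | methyl (7Z)-9-{[tert-butyl(diphenyl)silyl]oxy}-7-methyl-3-oxo-4-[(1R)-1,3,3-trimethyl-2-oxocyclohexyl]non-7-enoate | O=C1C(C)(C)CCC[C@]1(C)C(CC/C(C)=C\CO[Si](c2ccccc2)(c2ccccc2)C(C)(C)C)C(=O)CC(=O)OC
F5 | step 9 | methyl (2Z,7Z)-9-{[tert-butyl(diphenyl)silyl]oxy}-7-methyl-3-{[(trifluoromethyl)sulfonyl]oxy}-4-[(1R)-1,3,3-trimethyl-2-oxocyclohexyl]nona-2,7-dienoate | O=C1C(C)(C)CCC[C@]1(C)C(CC/C(C)=C\CO[Si](c2ccccc2)(c2ccccc2)C(C)(C)C)/C(OS(=O)(=O)C(F)(F)F)=C/C(=O)OC
F6 | step 12 | 15-{[tert-butyl(diphenyl)silyl]oxy}-6-(trimethylsilyloxy)labda-6,8,13Z-triene | CC(C)(C)[Si](c3ccccc3)(c3ccccc3)OC/C=C(/C)CCC1=C(C)C=C(O[Si](C)(C)C)[C@H]2C(C)(C)CCC[C@]12C
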